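(The data stem from a simulated flask with made-up constants.)

In a one-step world, L + E gives Z at the rate k[L][E], and one speed κ, k times the starting [L], describes the flask.

| flask | L | E | J | remark | time |
|---|---|---|---|---|---|
| north-west | 0.40 M | 0.90 equiv | 0.97 equiv | run made earlier |  |
| east | 0.40 M | 0.90 equiv | 1.3 equiv | run made earlier |  |
| south-east | 0.40 M | 0.90 equiv | 1.6 equiv | run made earlier |  |
| cedar | 0.40 M | 0.900 equiv | 2.00 equiv |  | 5.0 d |
| birch | 0.40 M | 0.900 equiv | 1.00 equiv |  | 5.0 d |

| run | time / d | L / % | Z / % |
|---|---|---|---|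
| north-west | 0.250 | 43.1 | 56.2 |
| north-west | 0.500 | 30.8 | 72.8 |
| north-west | 1.04 | 18.7 | 80.9 |
| north-west | 1.67 | 14.2 | 86.5 |
| north-west | 4.00 | 12.0 | 90.0 |
| east | 0.625 | 25.7 | 74.3 |
| east | 1.25 | 15.8 | 83.3 |
| east | 2.00 | 12.0 | 87.6 |
| east | 3.00 | 11.9 | 87.6 |
| east | 4.00 | 11.4 | 88.7 |
| south-east | 0.333 | 37.5 | 64.5 |
| south-east | 0.833 | 19.6 | 79.6 |
| south-east | 1.67 | 14.0 | 85.3 |
| south-east | 2.50 | 12.4 | 89.9 |
| south-east | 4.00 | 9.8 | 90.3 |

(scatter of a reading: 1 percentage point)



1. part of the L that has reacted at the end, cedar
2. part of the L that has reacted at the end, birch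
3. what raising the equivalents of J from its lowest to its highest value here does to the part of the L that has reacted (changes below 5 percentage points count as none) (it rises / it falls / no change)

E is charged below L, which makes it the limiting reagent: reacted L can approach 90.0% of the charge, and the reckoning needs only the small shortfall from that ceiling. Each E that reacts takes one L, so [L] − [E] stays at 10.0% of the L charge. Integrating the rate then gives [E]/[L] as the charged ratio times exp(−t/τ), where τ = 1/(excess × κ) is the tail time constant. It is the pseudo-first-order life of E in the excess of L. Since [E] is [L] less the excess, a single L reading yields κ: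

north-west: J 0.97 equiv, L 43.1% at 0.250 d, κ 6.35 d⁻¹
east: J 1.3 equiv, L 25.7% at 0.625 d, κ 6.20 d⁻¹
south-east: J 1.6 equiv, L 37.5% at 0.333 d, κ 6.15 d⁻¹

Reading down, J grows by a factor of 1.65, yet κ in the last row is lower than in the first. This reckoning therefore leaves J out of the rate and takes the mean κ, 6.23 d⁻¹, assuming the same for cedar, whose J lies beyond the rows. That makes τ 1.60 d, so 5.0 d is 3.12 time constants. The E still unreacted is then 0.416% of the L charge, which gives 89.6% reacted in both cedar and birch.

The forecast stands close to the 89.6% reckoned here, with 89.5% for cedar, 89.5% for birch and no change, holding that “E, at 0.90 equiv, sets the ceiling”.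

The simulation gives 89.6% for cedar and 89.6% for birch, and no change: the change is 0.016 percentage points.

    L + E → G + Z (k = 0.660 M⁻¹ h⁻¹)
    E + G ⇌ Q, settled at all times (K = 120 M⁻¹)
    G + J ⇌ D, settled at all times (K = 54000 M⁻¹)
    G + J ⇌ X, settled at all times (K = 520 M⁻¹)

In cedar at 5.00 d, E stands at 0.439% of its charge, and τ gave 0.462%. The neighbouring flask is cedar with L at 0.10 M instead of 0.40 M, the equivalents and time held. κ carries the starting [L] by its definition, so τ becomes 6.42 d, longer than the time, which is now 0.779 time constants. The same correction, 7.04% of the L charge, leaves 83.0% reacted. The neighbouring flask holds 83.1% reacted, with 7.6% of its E charge still there, unbound.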